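**Retrosynthetic overview**
1. Target ⇒ acyclic trihalotriene. One chloronium-triggered cation–olefin cyclisation makes the C3–C9 ring bond, C4–Cl and C7–Br; the cyclohexane is the only carbocycle and is formed last.
2. Trihalotriene ⇒ (Z,Z)-chlorodienol (C6–OH → Cl with inversion; C8–OSi → Br).
3. Chlorodienol ⇒ cyclic alkenyl boronate + (Z)-1,2-dichloroethene (Suzuki coupling fixes both Z alkenes).
4. Cyclic boronate ⇒ homoallylic alcohol + isopropenyl boronate (temporary B–O tether, ring-closing metathesis; this oxaborinine ring is opened again in the coupling).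
5. Homoallylic alcohol ⇒ 2-(silyloxymethyl)acrolein ⇒ 2-methylidenepropane-1,3-diol (asymmetric allylboration brings in the only external chirality).

Assumption: the target is exactly the enantiomer written, (1S,2R,4S,5S)-1-bromo-1-(bromomethyl)-2,4-dichloro-5-[(Z)-2-chloroethenyl]-5-methylcyclohexane, with C–Br, both ring C–Cl bonds and the chlorovinyl group on one face.

Chain numbering used below: ClC1H=C2H–C3(CH3)=C4H–C5H2–C6H(X)–C7(=C9H2)–C8H2Y; the ring is C3, C4, C5, C6, C7, C9.

**Step 1**
Reactants: 1 2-methylidenepropane-1,3-diol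
Product: 2 2-{[(tert-butyldimethylsilyl)oxy]methyl}prop-2-en-1-ol
Conditions: NaH (1.0 equiv), THF, 0 °C; TBSCl (1.0 equiv), 0 °C to rt
Reagents that add atoms: tert-butyldimethylsilyl chloride, CC(C)(C)[Si](C)(C)Cl
Why: The sparingly soluble monosodium alkoxide of the symmetric diol is silylated once (McDougal mono-protection, O-silylation), and no stereocentre is involved.

**Step 2**
Reactants: 2 2-{[(tert-butyldimethylsilyl)oxy]methyl}prop-2-en-1-ol
Product: 3 2-{[(tert-butyldimethylsilyl)oxy]methyl}prop-2-enal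
Conditions: MnO2 (activated, 10 equiv), CH2Cl2, rt
Reagents that add atoms: none
Why: Allylic alcohol oxidation with MnO2 stops at the enal and leaves the silyl ether and the 1,1-disubstituted alkene untouched.

**Step 3**
Reactants: 3 2-{[(tert-butyldimethylsilyl)oxy]methyl}prop-2-enal
Product: 5 (S)-2-{[(tert-butyldimethylsilyl)oxy]methyl}hexa-1,5-dien-3-ol, via borinate ester 4 (not isolated)
Conditions: (−)-Ipc2BOMe, CH2=CHCH2MgBr, Et2O, 0 °C to rt; 3, −78 °C; then NaOH, H2O2, rt
Reagents that add atoms: allylmagnesium bromide, C=CC[Mg]Br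
Why: Brown asymmetric allylboration, in which the B-allyl reagent from (+)-α-pinene adds through a closed chair transition state to one aldehyde face and, as with benzaldehyde (aldehyde substituent outranks allyl), gives the (S)-carbinol, the single stereocentre (C6) that later controls the other three.

**Step 4**
Reactants: 6 isopropenylmagnesium bromide CH2=C(CH3)MgBr
Product: 8 diisopropyl isopropenylboronate CH2=C(CH3)B(Oi-Pr)2, via ate complex 7 (not isolated)
Conditions: B(Oi-Pr)3, Et2O, −78 °C to rt; HCl in Et2O, 0 °C; distil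
Reagents that add atoms: triisopropyl borate, CC(C)OB(OC(C)C)OC(C)C
Why: Standard boronic ester synthesis by Grignard addition to a trialkyl borate and acid collapse of the ate complex, with no stereocentre involved.

**Step 5**
Reactants: 5 (S)-2-{[(tert-butyldimethylsilyl)oxy]methyl}hexa-1,5-dien-3-ol; 8 diisopropyl isopropenylboronate
Product: 10 (S)-tert-butyl{[2-(3-methyl-2-(propan-2-yloxy)-5,6-dihydro-2H-1,2-oxaborinin-6-yl)prop-2-en-1-yl]oxy}dimethylsilane, via mixed boronate 9 (not isolated)
Conditions: 8 (1.2 equiv), CH2Cl2, rt, then evaporate (removes i-PrOH); (H2IMes)(PCy3)Cl2Ru=CHPh (second-generation Grubbs catalyst, 5 mol%), CH2Cl2, 40 °C; used crude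
Reagents that add atoms: none
Why: Boron-tethered ring-closing metathesis (boronic ester annulation): transesterification ties the isopropenylboron unit to the carbinol oxygen, RCM between the allyl and isopropenyl alkenes closes the six-membered oxaborinine, and the ring forces boron cis to C5 on the new trisubstituted C3=C4 alkene while C6 is untouched.

**Step 6**
Reactants: 10 (S)-cyclic alkenyl boronate from step 5; 11 (Z)-1,2-dichloroethene (10 equiv)
Product: 12 (3S,5Z,7Z)-2-{[(tert-butyldimethylsilyl)oxy]methyl}-8-chloro-6-methylocta-1,5,7-trien-3-ol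
Conditions: Pd(PPh3)4 (5 mol%), K3PO4 (3 equiv), THF/H2O, 45 °C, sealed tube
Reagents that add atoms: none
Why: Suzuki–Miyaura coupling in which zerovalent palladium inserts into one C–Cl bond of the (Z)-dihalide and the alkenyl boronate transmetalates, both with retention, so the 1Z geometry comes from 11 and the 3Z geometry from the former ring, while excess 11 suppresses double coupling.

**Step 7**
Reactants: 12 (3S,5Z,7Z)-2-{[(tert-butyldimethylsilyl)oxy]methyl}-8-chloro-6-methylocta-1,5,7-trien-3-ol
Product: 13 tert-butyl{[(3R,5Z,7Z)-3,8-dichloro-6-methyl-2-methylideneocta-5,7-dien-1-yl]oxy}dimethylsilane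
Conditions: PPh3 (1.3 equiv), Cl3CCOCCl3 (2 equiv), CH2Cl2, 0 °C
Reagents that add atoms: hexachloroacetone, ClC(Cl)(Cl)C(=O)C(Cl)(Cl)Cl
Why: Magid deoxychlorination (PPh3/hexachloroacetone), in which the alkoxyphosphonium chloride ion pair collapses by SN2 to the secondary allylic chloride with inversion (S to R at C6) and without allylic transposition.

**Step 8**
Reactants: 13 tert-butyl{[(3R,5Z,7Z)-3,8-dichloro-6-methyl-2-methylideneocta-5,7-dien-1-yl]oxy}dimethylsilane
Product: 14 (1Z,3Z,6R)-7-(bromomethyl)-1,6-dichloro-3-methylocta-1,3,7-triene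
Conditions: Ph3PBr2 (1.5 equiv), CH2Cl2, 0 °C to rt
Reagents that add atoms: dibromotriphenylphosphorane, BrP(Br)(c1ccccc1)(c1ccccc1)c1ccccc1
Why: Direct silyl ether to bromide exchange with Ph3PBr2 (Palomo protocol), where the ether oxygen is activated on phosphorus and bromide displaces at the primary allylic carbon (SN2 and SN2′ give the same product because the allyl unit is symmetric about C7), leaving C6 untouched.

**Step 9**
Reactants: 14 (1Z,3Z,6R)-7-(bromomethyl)-1,6-dichloro-3-methylocta-1,3,7-triene
Product: 16 (1S,2R,4S,5S)-1-bromo-1-(bromomethyl)-2,4-dichloro-5-[(Z)-2-chloroethenyl]-5-methylcyclohexane, via spiro bromonium salt 15 (not isolated)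
Conditions: 14 added to [Et2SCl][SbCl6] (1.0 equiv, prepared beforehand from Et2S, SbCl5 and Cl2), MeNO2, −25 °C, 2 min; then n-Bu4NBr (3 equiv), −25 to 0 °C
Reagents that add atoms: chlorodiethylsulfonium hexachloroantimonate, CC[S+](Cl)CC.Cl[Sb-](Cl)(Cl)(Cl)(Cl)Cl; tetrabutylammonium bromide, CCCC[N+](CCCC)(CCCC)CCCC.[Br-]
Why: Proposed new method: the chlorosulfonium salt transfers Cl+ to C4 of the chlorodiene (the C7=C9 alkene is deactivated by its two allylic halogens), C9 attacks C3 anti to the new chlorine through a chair in which the C6–Cl bond lies equatorial in the plane of the attacking alkene (so C4–Cl ends 1,3-cis to C6–Cl) and the 3Z geometry puts the chlorovinyl group axial and cis to C4–Cl, the developing C7 cation is bridged by the C8 bromine anti to the new C3–C9 bond to give spiro bromonium ion 15, and bromide, added only after the Cl+ is consumed because Cl+ would oxidise it, opens 15 at the tertiary carbon with inversion to the axial C7–Br, so C6 alone fixes C3, C4 and C7; the closest known chemistry is halonium-induced polyene cyclisation with [Et2SCl][SbCl6] and its bromine analogue, combined with neighbouring-group participation by β-bromine and anti opening of bromonium ions by bromide.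

**Compound list**
1 | 2-methylidenepropane-1,3-diol | C=C(CO)CO | starting material
2 | 2-{[(tert-butyldimethylsilyl)oxy]methyl}prop-2-en-1-ol | C=C(CO)CO[Si](C)(C)C(C)(C)C | intermediate
3 | 2-{[(tert-butyldimethylsilyl)oxy]methyl}prop-2-enal | C=C(C=O)CO[Si](C)(C)C(C)(C)C | intermediate
4 | (S)-2-{[(tert-butyldimethylsilyl)oxy]methyl}hexa-1,5-dien-3-yl diisopinocampheylborinate (Ipc groups from (+)-α-pinene; not isolated) | C=CC[C@H](OB([C@@H]1C[C@@H]2C[C@H]([C@H]1C)C2(C)C)[C@@H]1C[C@@H]2C[C@H]([C@H]1C)C2(C)C)C(=C)CO[Si](C)(C)C(C)(C)C | intermediate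
5 | (S)-2-{[(tert-butyldimethylsilyl)oxy]methyl}hexa-1,5-dien-3-ol | C=CC[C@H](O)C(=C)CO[Si](C)(C)C(C)(C)C | intermediate
6 | isopropenylmagnesium bromide | CC(=C)[Mg]Br | starting material
7 | bromomagnesium triisopropoxy(isopropenyl)borate (not isolated) | CC(=C)[B-](OC(C)C)(OC(C)C)OC(C)C.[Mg+]Br | intermediate
8 | diisopropyl isopropenylboronate | CC(=C)B(OC(C)C)OC(C)C | intermediate
9 | isopropyl (S)-2-{[(tert-butyldimethylsilyl)oxy]methyl}hexa-1,5-dien-3-yl isopropenylboronate (not isolated) | C=CC[C@H](OB(OC(C)C)C(C)=C)C(=C)CO[Si](C)(C)C(C)(C)C | intermediate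
10 | (S)-tert-butyl{[2-(3-methyl-2-(propan-2-yloxy)-5,6-dihydro-2H-1,2-oxaborinin-6-yl)prop-2-en-1-yl]oxy}dimethylsilane | CC1=CC[C@@H](C(=C)CO[Si](C)(C)C(C)(C)C)OB1OC(C)C | intermediate
11 | (Z)-1,2-dichloroethene | Cl/C=C\Cl | starting material
12 | (3S,5Z,7Z)-2-{[(tert-butyldimethylsilyl)oxy]methyl}-8-chloro-6-methylocta-1,5,7-trien-3-ol | Cl/C=C\C(C)=C/C[C@H](O)C(=C)CO[Si](C)(C)C(C)(C)C | intermediate
13 | tert-butyl{[(3R,5Z,7Z)-3,8-dichloro-6-methyl-2-methylideneocta-5,7-dien-1-yl]oxy}dimethylsilane | Cl/C=C\C(C)=C/C[C@@H](Cl)C(=C)CO[Si](C)(C)C(C)(C)C | intermediate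
14 | (1Z,3Z,6R)-7-(bromomethyl)-1,6-dichloro-3-methylocta-1,3,7-triene | Cl/C=C\C(C)=C/C[C@@H](Cl)C(=C)CBr | intermediate
15 | spiro bromonium hexachloroantimonate of the cyclised skeleton; Br+ bridges C7 and C8 on the face opposite to the chlorovinyl group and the two ring chlorines (not isolated) | C[C@@]1(/C=C\Cl)C[C@]2(C[Br+]2)[C@H](Cl)C[C@@H]1Cl.Cl[Sb-](Cl)(Cl)(Cl)(Cl)Cl | intermediate
16 | (1S,2R,4S,5S)-1-bromo-1-(bromomethyl)-2,4-dichloro-5-[(Z)-2-chloroethenyl]-5-methylcyclohexane | C[C@@]1(/C=C\Cl)C[C@@](Br)(CBr)[C@H](Cl)C[C@@H]1Cl | target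

**Step count**
Total steps: 9. Longest linear sequence: 8 steps (1 → 2 → 3 → 5 → 10 → 12 → 13 → 14 → 16); step 4 is a one-step side branch.

**Three steps most likely to fail**

Step 9 (cyclisation cascade). The risks are: Cl+ attack at the wrong alkene; chloride from SbCl6− or proton loss intercepting 15 before bromide arrives; and Br+ transfer from 15 to unreacted 14 (hence the inverse addition). The fallback sets out from 14 and returns at 16. It accepts chloride as the terminating nucleophile and then exchanges it. Compound 14 is treated with [Et2SCl][SbCl6] (1.1 equiv, MeNO2, −25 °C) with no bromide quench, so that SbCl6− opens the bromonium ion and gives the tertiary chloride (1S,2R,4S,5S)-1-(bromomethyl)-1,2,4-trichloro-5-[(Z)-2-chloroethenyl]-5-methylcyclohexane F1. F1 is then treated with Me3SiBr (5 equiv) and catalytic ZnBr2 in CH2Cl2 at 0 °C. Only the tertiary C–Cl ionises, assisted by the neighbouring bromine; bromonium ion 15 re-forms and is opened anti by bromide, so the exchange goes with net retention to 16.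

Step 6 (Suzuki coupling of a hindered cyclic alkenyl boronate with a vinyl chloride). The risks are slow transmetalation, protodeboronation and double coupling. The fallback sets out from 5 and returns at 12, replacing the boron tether and cross-coupling by an ester tether and carbonyl olefination. Alcohol 5 is acylated with methacryloyl chloride (Et3N, DMAP, CH2Cl2, 0 °C) to (S)-2-{[(tert-butyldimethylsilyl)oxy]methyl}hexa-1,5-dien-3-yl 2-methylprop-2-enoate F2. Ring-closing metathesis with (H2IMes)(PCy3)Cl2Ru=CHPh (CH2Cl2, 40 °C) gives (S)-6-(3-{[tert-butyldimethylsilyl]oxy}prop-1-en-2-yl)-3-methyl-5,6-dihydro-2H-pyran-2-one F3, whose ring holds the C3=C4 alkene Z. Reduction with i-Bu2AlH (CH2Cl2, −78 °C) gives (6S)-6-(3-{[tert-butyldimethylsilyl]oxy}prop-1-en-2-yl)-3-methyl-5,6-dihydro-2H-pyran-2-ol F4 as a mixture of anomers. Wittig chloromethylenation of its open hydroxy-enal form with Ph3P=CHCl (from [Ph3PCH2Cl]Cl and NaN(SiMe3)2, THF, −78 °C to rt) gives 12; the C1=C2 geometry comes out as a Z/E mixture that must be separated.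

Step 8 (direct silyl ether to bromide exchange next to a secondary allylic chloride and an acid-sensitive diene). The risks are bromide exchange or SN2′ at C6 and diene isomerisation by adventitious HBr. The fallback sets out from 13 and returns at 14, using stepwise unmasking then bromination. The silyl group is removed with HF·pyridine (THF, 0 °C) to give (3R,5Z,7Z)-3,8-dichloro-6-methyl-2-methylideneocta-5,7-dien-1-ol F5. The primary allylic alcohol is then brominated under Appel conditions (CBr4, PPh3, CH2Cl2, −20 °C) to 14.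

**Further compounds**
F1 | step 9 | (1S,2R,4S,5S)-1-(bromomethyl)-1,2,4-trichloro-5-[(Z)-2-chloroethenyl]-5-methylcyclohexane | C[C@@]1(/C=C\Cl)C[C@@](Cl)(CBr)[C@H](Cl)C[C@@H]1Cl
F2 | step 6 | (S)-2-{[(tert-butyldimethylsilyl)oxy]methyl}hexa-1,5-dien-3-yl 2-methylprop-2-enoate | C=CC[C@H](OC(=O)C(C)=C)C(=C)CO[Si](C)(C)C(C)(C)C
F3 | step 6 | (S)-6-(3-{[tert-butyldimethylsilyl]oxy}prop-1-en-2-yl)-3-methyl-5,6-dihydro-2H-pyran-2-one | CC1=CC[C@@H](C(=C)CO[Si](C)(C)C(C)(C)C)OC1=O
F4 | step 6 | (6S)-6-(3-{[tert-butyldimethylsilyl]oxy}prop-1-en-2-yl)-3-methyl-5,6-dihydro-2H-pyran-2-ol (both anomers) | CC1=CC[C@@H](C(=C)CO[Si](C)(C)C(C)(C)C)OC1O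
F5 | step 8 | (3R,5Z,7Z)-3,8-dichloro-6-methyl-2-methylideneocta-5,7-dien-1-ol | Cl/C=C\C(C)=C/C[C@@H](Cl)C(=C)CO
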